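**Remark on the chemistry:** the target has no stereocentre and no C=C geometry, so it is achiral. The requirement "single enantiomer" is met by constitution alone, and the only isomer problem is regiochemical (linear against branched acyl chain).

**Route in one sentence:** linear-selective palladium-hydride alkoxycarbonylation that joins icos-1-ene, carbon monoxide and 2-phenylethanol in one operation.

## Structural features

- The target is an ester of two unbranched parts: a saturated C21 acyl chain (C1 the ester carbonyl, C2–C20 methylenes, C21 the methyl group) and a 2-phenylethoxy group (O–CH2–CH2–C6H5).
- The only ring is the monosubstituted benzene ring. There is no stereocentre and no alkene.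
- The only reactive group is the ester, which is sensitive to strong base, hydride and nucleophiles. The homobenzylic C–O bond is not a benzylic one and tolerates weak acid and hydrogenation conditions.
- The difficulty is one of provenance, not of reactivity. The acyl chain has an odd number of carbons (21), whereas fats and ethylene oligomers supply even-numbered chains, so one carbon must be added to a C20 unit or the chain must be assembled from fragments.
- C1 is a single carbon at the carboxyl oxidation level, placed between a primary alkyl terminus (C2) and an alkoxy oxygen, and C2–C3 is an unfunctionalised CH2–CH2 unit.
- The key step exploits exactly this pattern. It arises when H and C(=O)OR add across a terminal C=C bond in the anti-Markovnikov sense, with carbon monoxide as the source of C1.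
- The one selectivity issue is linear against branched. Acylation at the internal carbon would give a 2-methyl-branched isomer with a stereocentre at C2 and nearly the same polarity as the target.

## Logic of the disconnections

**Disconnection of 4 into 1, 2 and 3.** The bonds cut are C1–C2 and C1–O(alkyl) of 4, and the hydrogen on C3 is returned to the alcohol. The cut is placed at C1 because this is the "odd" carbon. Removing it as 2 leaves an even-numbered C20 1-alkene, 1, on one side and the intact alcohol 3 on the other. The gain in simplicity is the largest available: 4 falls in one operation into three purchasable components, with no activating group, no protecting group and no co-product. The demand on the forward step is regiocontrol: the acyl group must be placed on the terminal carbon of 1 and not on its C2. The step must also tolerate migration of the double bond of 1 along the chain without loss of material.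

**Starting materials.** 1, 2 and 3 are purchased, so no further disconnection is needed.

## Other disconnections considered

**Alternative 1:** the first that comes to mind.
- Cut: the C1–O acyl bond.
- Forward key step: esterification of heneicosanoic acid A1 with 3, either with a carbodiimide and DMAP or by way of heneicosanoyl chloride A2.
- Ground for preferring the chosen plan: this step forms only the C–O bond and leaves the odd C21 chain to the supplier of A1, which is itself a one-carbon homologue of C20 feedstock. The homologation is therefore hidden, not solved. The step count is the same, but it needs a stoichiometric activating agent and gives a stoichiometric co-product, whereas the chosen step is a pure addition that builds the chain and the ester together.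

**Alternative 2:**
- Cut: the C4–C5 bond.
- Forward key step: mixed Kolbe anodic decarboxylative cross-coupling of stearic acid A3 with the half-ester 5-oxo-5-(2-phenylethoxy)pentanoic acid A5. A5 is made by opening glutaric anhydride A4 with 3.
- Ground for preferring the chosen plan: the two alkyl radicals couple statistically, so homo-coupling of each partner cannot be avoided and must be paid for with an excess of one acid. The benzene ring competes with the carboxylates for the anode surface. The plan needs two steps against one. Its merit is that the position of the new bond is fixed by the carboxyl groups, and it is therefore kept as the fallback.

**Alternative 3:**
- Cut: a C4=C5 double bond introduced retrosynthetically.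
- Forward key step: olefin cross-metathesis of 2-phenylethyl pent-4-enoate A7 (from pent-4-enoic acid A6 and 3) with octadec-1-ene A8 to give 2-phenylethyl (E)-henicos-4-enoate A9 (as an E/Z mixture), followed by hydrogenation.
- Ground for preferring the chosen plan: three steps against one. Cross-metathesis of two unhindered terminal alkenes is statistical. The alkene is made only to be erased in a separate reduction, whereas the chosen step delivers the chain at its final oxidation level.

Key step: step 1

## Route

Step 1
Reactants: 1 icos-1-ene (1-eicosene); 2 carbon monoxide; 3 2-phenylethanol
Product: 4 2-phenylethyl heneicosanoate (phenylethyl n-heneicosanoate, the target)
Conditions: Pd(OAc)2 (1 mol%), 1,2-bis(di-tert-butylphosphinomethyl)benzene (4 mol%), MsOH (10 mol%), CO (30 bar), 3 (3 equiv), toluene, 100 °C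
Reagents that add atoms: none
Why: Pd-catalysed hydroalkoxycarbonylation (hydroesterification) of a 1-alkene by the hydride cycle: MsOH and the alcohol turn the Pd(II)/diphosphine precursor into a cationic Pd–H, which adds across C1=C2 of 1, CO inserts into the Pd–alkyl bond, and 3 cleaves the Pd–acyl bond to release 4 and return Pd–H. The closest known reaction type is the linear-selective, isomerising alkoxycarbonylation of long-chain alkenes with primary alcohols under Pd/bulky diphosphine/sulfonic acid catalysis. No ring is closed and no stereocentre is created; the step forms C1–C2 and C1–O of 4 and places H on C3. The selectivity needed is regiochemical, acyl on the terminal carbon and not on C2 of 1: olefin insertion and β-hydride elimination are fast and reversible, so all Pd–alkyl isomers interconvert, and the four tert-butyl groups of the wide-bite-angle ligand make CO insertion and alcoholysis much faster for the unhindered primary alkyl and acyl (Curtin–Hammett selection). For the same reason, 1 that has isomerised to internal icosenes is not lost, since chain-walking returns Pd to the chain end before carbonylation. The substrate helps: 1 is unbranched and carries no second functional group, and 3 is an unhindered primary alcohol whose benzene ring and C–O bond are inert to the weakly acidic medium; the excess of 3 keeps the alcoholysis, the slow step, fast enough to outrun loss of palladium. All atoms of 1, 2 and 3 end up in 4, so the step has no co-product; excess 3 is distilled off and 4 is recrystallised.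

## Compound list

1 | icos-1-ene (1-eicosene) | CCCCCCCCCCCCCCCCCCC=C | starting material
2 | carbon monoxide | [C-]#[O+] | starting material
3 | 2-phenylethanol | OCCc1ccccc1 | starting material
4 | 2-phenylethyl heneicosanoate (phenylethyl n-heneicosanoate) | CCCCCCCCCCCCCCCCCCCCC(=O)OCCc1ccccc1 | target

## Step count and risk

Total step count: 1. Longest linear sequence: 1 step.

The route has a single step, so the key step is the only one that can be ranked.

**Step 1 (key step).** Three things are most likely to go wrong.
- Incomplete regiocontrol: carbonylation at the secondary Pd–alkyl would give a racemic, methyl-branched isomeric ester of almost the same polarity, whose removal would rest on crystallisation alone.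
- Loss of catalyst: 3 is more dilute than the neat methanol usual for this reaction type, so alcoholysis of the Pd–acyl may be slow enough for the palladium to be reduced to inactive metal before conversion is complete.
- Chain-length homologues: if the lot of 1 is not homogeneous, homologues would be carried through unchanged.

**Fallback for step 1.** The fallback sets out from 3 and comes back to the route at 4. It is a decarboxylative assembly of the chain in place of a carbonylation.
- 3 opens glutaric anhydride A4 (DMAP cat., toluene, 80 °C) to give 5-oxo-5-(2-phenylethoxy)pentanoic acid F1 (the same structure as A5). This is an addition without co-product.
- F1 is then electrolysed together with an excess of stearic acid A3 in an undivided cell at a smooth platinum anode (MeOH, about one tenth of the acid neutralised with KOH, 45 °C, high current density).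
- This is a mixed Kolbe electrolysis: both carboxylates lose CO2 at the anode, and cross-coupling of the two primary alkyl radicals forms the C4–C5 bond of 4 directly.
- Because the position of the new bond is fixed by the two carboxyl groups, no branched isomer can arise. Chain-length purity is set by A3.
- The price is statistical homo-coupling of each radical. This should give a hydrocarbon and a diester that differ widely in polarity from 4 and are removed by chromatography.
- The weakly acidic carboxylate buffer should leave the ester of F1 and of 4 untouched.

## Further compounds

F1 | step 1 | 5-oxo-5-(2-phenylethoxy)pentanoic acid (mono(2-phenylethyl) glutarate) | OC(=O)CCCC(=O)OCCc1ccccc1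
A1 | alternative 1 | heneicosanoic acid | CCCCCCCCCCCCCCCCCCCCC(=O)O
A2 | alternative 1 | heneicosanoyl chloride | CCCCCCCCCCCCCCCCCCCCC(=O)Cl
A3 | alternative 2 | stearic acid (octadecanoic acid) | CCCCCCCCCCCCCCCCCC(=O)O
A4 | alternative 2 | glutaric anhydride | O=C1CCCC(=O)O1
A5 | alternative 2 | 5-oxo-5-(2-phenylethoxy)pentanoic acid | OC(=O)CCCC(=O)OCCc1ccccc1
A6 | alternative 3 | pent-4-enoic acid | C=CCCC(=O)O
A7 | alternative 3 | 2-phenylethyl pent-4-enoate | C=CCCC(=O)OCCc1ccccc1
A8 | alternative 3 | octadec-1-ene | CCCCCCCCCCCCCCCCC=C
A9 | alternative 3 | 2-phenylethyl (E)-henicos-4-enoate | CCCCCCCCCCCCCCCC/C=C/CCC(=O)OCCc1ccccc1
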